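**Retrosynthetic overview**

- Octacosanolide has a single ring, the 29-membered lactone, and it is closed last by macrolactonization of 28-hydroxyoctacosanoic acid.
- The seco acid comes from a C28 chain with a benzyl ether at C28, a methyl ester at C1 and a ketone at C14; the ketone is removed by Wolff–Kishner reduction.
- The C14 ketone marks the key C14–C15 bond: a crossed Claisen condensation of the lithium enolate of tert-butyl 15-(benzyloxy)pentadecanoate with methyl 14-chloro-14-oxotetradecanoate, followed by loss of the tert-butoxycarbonyl carbon.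
- The two C14 halves come from 15-pentadecanolide and tetradecanedioic acid.

Assumption: the target has no stereocentre, so there is no enantiomer to select; the one stereocentre that arises in the β-keto ester intermediates is racemic and is erased at the decarboxylation.

**Route**

Step 1
Reactants: 1 15-pentadecanolide (oxacyclohexadecan-2-one)
Product: 3 15-(benzyloxy)pentadecanoic acid, via potassium 15-hydroxypentadecanoate 2 (not isolated)
Conditions: KOH (powdered, 5 equiv), BnBr (3 equiv), toluene, reflux, 24 h; then KOH, MeOH/H2O, reflux, 2 h (cleaves any benzyl ester); 2 M HCl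
Reagents that add atoms: benzyl bromide BrCc1ccccc1; potassium hydroxide [K+].[OH-]
Why: Saponification of the lactone followed by Williamson etherification of the ω-alkoxide gives the benzyl ether acid in one pot, with no stereocentre involved.

Step 2
Reactants: 3 15-(benzyloxy)pentadecanoic acid
Product: 4 tert-butyl 15-(benzyloxy)pentadecanoate
Conditions: Cl3CC(=NH)OtBu (2 equiv), BF3·OEt2 (5 mol %), CH2Cl2/cyclohexane, rt, 16 h
Reagents that add atoms: tert-butyl 2,2,2-trichloroacetimidate CC(C)(C)OC(=N)C(Cl)(Cl)Cl
Why: Acid-catalysed trichloroacetimidate esterification installs the tert-butyl ester under mild conditions that leave the benzyl ether untouched, and gives an ester whose enolate does not self-condense.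

Step 3
Reactants: 5 tetradecanedioic acid
Product: 6 dimethyl tetradecanedioate
Conditions: MeOH, H2SO4 (cat.), reflux, 8 h
Reagents that add atoms: methanol CO
Why: Fischer esterification is driven to the diester by the large excess of methanol.

Step 4
Reactants: 6 dimethyl tetradecanedioate
Product: 8 14-methoxy-14-oxotetradecanoic acid, via barium half-ester salt 7 (not isolated)
Conditions: Ba(OH)2 (0.5 equiv), MeOH, 35 °C, 24 h; then 2 M HCl, Et2O (unreacted 6 recycled)
Reagents that add atoms: barium hydroxide [Ba+2].[OH-].[OH-]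
Why: Partial saponification stops at the half ester because its barium salt precipitates from methanol and is withdrawn from further hydrolysis.

Step 5
Reactants: 8 14-methoxy-14-oxotetradecanoic acid
Product: 9 methyl 14-chloro-14-oxotetradecanoate
Conditions: (COCl)2 (1.5 equiv), DMF (cat.), CH2Cl2, 0 °C to rt, 2 h; evaporate, use crude
Reagents that add atoms: oxalyl chloride ClC(=O)C(=O)Cl
Why: DMF-catalysed (Vilsmeier-type) acid chloride formation is clean, gives only gaseous by-products and does not touch the methyl ester.

Step 6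
Reactants: 4 tert-butyl 15-(benzyloxy)pentadecanoate (2.2 equiv), 9 methyl 14-chloro-14-oxotetradecanoate (1.0 equiv)
Product: 12 1-tert-butyl 16-methyl 2-[13-(benzyloxy)tridecyl]-3-oxohexadecanedioate, via lithium ester enolate 10 (not isolated), via lithium keto ester enolate 11 (not isolated)
Conditions: LiN(iPr)2 (2.2 equiv), THF, −78 °C, 45 min; then 9 in THF, −78 °C, 1 h; 1 M HCl, −78 °C to rt (excess 4 recovered)
Reagents that add atoms: none
Why: Crossed Claisen condensation by C-acylation of a preformed lithium tert-butyl ester enolate with an acid chloride forms the C14–C15 bond; the second equivalent of enolate deprotonates the product and so prevents over-acylation, and the new α-stereocentre is formed racemic and removed in step 7.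

Step 7
Reactants: 12 1-tert-butyl 16-methyl 2-[13-(benzyloxy)tridecyl]-3-oxohexadecanedioate
Product: 14 methyl 28-(benzyloxy)-14-oxooctacosanoate, via free β-keto acid 13 (not isolated)
Conditions: TFA/CH2Cl2 (1:4), rt, 3 h; evaporate; toluene, 80 °C, 1 h
Reagents that add atoms: none
Why: Acidolysis of the tert-butyl ester and thermal β-keto acid decarboxylation remove the extra carbon selectively, since the methyl ester and benzyl ether are inert to TFA at rt, and this erases the only stereocentre.

Step 8
Reactants: 14 methyl 28-(benzyloxy)-14-oxooctacosanoate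
Product: 17 28-(benzyloxy)octacosanoic acid, via potassium keto carboxylate 15 (not isolated), via potassium hydrazone carboxylate 16 (not isolated)
Conditions: KOH (6 equiv), diethylene glycol, 120 °C, 1 h; N2H4·H2O (5 equiv), 130 °C, 2 h; distil to 200 °C, 4 h; 2 M HCl
Reagents that add atoms: potassium hydroxide [K+].[OH-]
Why: Wolff–Kishner reduction in the Huang-Minlon form turns the mid-chain ketone into CH2 while the same base saponifies the methyl ester, and the benzyl ether is stable to hot alkali.

Step 9
Reactants: 17 28-(benzyloxy)octacosanoic acid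
Product: 18 28-hydroxyoctacosanoic acid
Conditions: H2 (1 atm), 10% Pd/C, THF/AcOH (10:1), 50 °C, 12 h; filter hot
Reagents that add atoms: none
Why: Catalytic hydrogenolysis of the benzyl ether frees the primary alcohol with nothing else in the saturated chain able to react.

Step 10
Reactants: 18 28-hydroxyoctacosanoic acid
Product: 20 octacosanolide, via mixed anhydride 19 (not isolated)
Conditions: 2,4,6-Cl3C6H2COCl (1.3 equiv), Et3N (1.5 equiv), THF, 40 °C, 2 h; then syringe-pump addition over 10 h to DMAP (6 equiv), toluene, 110 °C (final 1 mM)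
Reagents that add atoms: none
Why: Yamaguchi macrolactonization under high dilution closes the strain-free 29-membered ring through the DMAP-activated mixed anhydride, favouring cyclisation over oligomerisation.

**Compound list**

1 | 15-pentadecanolide (oxacyclohexadecan-2-one) | O=C1CCCCCCCCCCCCCCO1 | starting material
2 | potassium 15-hydroxypentadecanoate | [K+].[O-]C(=O)CCCCCCCCCCCCCCO | intermediate
3 | 15-(benzyloxy)pentadecanoic acid | OC(=O)CCCCCCCCCCCCCCOCc1ccccc1 | intermediate
4 | tert-butyl 15-(benzyloxy)pentadecanoate | CC(C)(C)OC(=O)CCCCCCCCCCCCCCOCc1ccccc1 | intermediate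
5 | tetradecanedioic acid | OC(=O)CCCCCCCCCCCCC(=O)O | starting material
6 | dimethyl tetradecanedioate | COC(=O)CCCCCCCCCCCCC(=O)OC | intermediate
7 | barium bis(14-methoxy-14-oxotetradecanoate) | [Ba+2].COC(=O)CCCCCCCCCCCCC(=O)[O-].COC(=O)CCCCCCCCCCCCC(=O)[O-] | intermediate
8 | 14-methoxy-14-oxotetradecanoic acid | COC(=O)CCCCCCCCCCCCC(=O)O | intermediate
9 | methyl 14-chloro-14-oxotetradecanoate | COC(=O)CCCCCCCCCCCCC(=O)Cl | intermediate
10 | lithium 15-(benzyloxy)-1-tert-butoxypentadec-1-en-1-olate | [Li+].[O-]C(OC(C)(C)C)=CCCCCCCCCCCCCCOCc1ccccc1 | intermediate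
11 | lithium enolate of 12 (3-olate, C2=C3) | [Li+].COC(=O)CCCCCCCCCCCCC([O-])=C(CCCCCCCCCCCCCOCc1ccccc1)C(=O)OC(C)(C)C | intermediate
12 | 1-tert-butyl 16-methyl 2-[13-(benzyloxy)tridecyl]-3-oxohexadecanedioate (racemic) | COC(=O)CCCCCCCCCCCCC(=O)C(CCCCCCCCCCCCCOCc1ccccc1)C(=O)OC(C)(C)C | intermediate
13 | 2-[13-(benzyloxy)tridecyl]-16-methoxy-3,16-dioxohexadecanoic acid (racemic) | COC(=O)CCCCCCCCCCCCC(=O)C(CCCCCCCCCCCCCOCc1ccccc1)C(=O)O | intermediate
14 | methyl 28-(benzyloxy)-14-oxooctacosanoate | COC(=O)CCCCCCCCCCCCC(=O)CCCCCCCCCCCCCCOCc1ccccc1 | intermediate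
15 | potassium 28-(benzyloxy)-14-oxooctacosanoate | [K+].[O-]C(=O)CCCCCCCCCCCCC(=O)CCCCCCCCCCCCCCOCc1ccccc1 | intermediate
16 | potassium 28-(benzyloxy)-14-hydrazinylideneoctacosanoate | [K+].[O-]C(=O)CCCCCCCCCCCCC(=NN)CCCCCCCCCCCCCCOCc1ccccc1 | intermediate
17 | 28-(benzyloxy)octacosanoic acid | OC(=O)CCCCCCCCCCCCCCCCCCCCCCCCCCCOCc1ccccc1 | intermediate
18 | 28-hydroxyoctacosanoic acid | OC(=O)CCCCCCCCCCCCCCCCCCCCCCCCCCCO | intermediate
19 | 28-hydroxyoctacosanoic 2,4,6-trichlorobenzoic anhydride | OCCCCCCCCCCCCCCCCCCCCCCCCCCCC(=O)OC(=O)c1c(Cl)cc(Cl)cc1Cl | intermediate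
20 | octacosanolide (oxacyclononacosan-2-one) | O=C1CCCCCCCCCCCCCCCCCCCCCCCCCCCO1 | target

**Summary**

Total step count: 10. Longest linear sequence: 8 steps (5 to 20 through steps 3, 4, 5, 6, 7, 8, 9 and 10); the other branch (1 to 20) is 7 steps.

Steps most likely to fail, with fallbacks:

Step 6 (crossed Claisen acylation). The acid chloride may be deprotonated to a ketene or O-acylate the enolate. The fallback replaces the acylation by an aldol addition followed by oxidation. It sets out from 9, which is reduced with LiAlH(OtBu)3 (THF, −78 °C) to methyl 14-oxotetradecanoate F1. Enolate 10 (1.1 equiv, made from 4 as in step 6) is added to the aldehyde at −78 °C to give 1-tert-butyl 16-methyl 2-[13-(benzyloxy)tridecyl]-3-hydroxyhexadecanedioate F2 as a diastereomer mixture. Oxidation with Dess–Martin periodinane (NaHCO3, CH2Cl2, rt) brings the sequence back to the route at 12.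

Step 8 (Wolff–Kishner reduction). The waxy potassium soap may mix poorly, and azine formation or incomplete reduction is possible. The fallback removes the oxygen by a radical route. It sets out from 14, which NaBH4 (THF/MeOH, 0 °C) reduces to methyl 28-(benzyloxy)-14-hydroxyoctacosanoate F3. Phenyl chlorothionoformate (pyridine, DMAP, CH2Cl2) converts this into methyl 28-(benzyloxy)-14-[(phenoxycarbonothioyl)oxy]octacosanoate F4. Barton–McCombie deoxygenation (Bu3SnH, AIBN, toluene, 110 °C) gives methyl 28-(benzyloxy)octacosanoate F5, and saponification (LiOH, THF/MeOH/H2O, 50 °C; HCl) comes back to the route at 17.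

Step 10 (macrolactonization). The poorly soluble seco acid may give diolide and oligomers through acyl activation. The fallback closes the ring by alkylation at the other terminus. It sets out from 18, which 48% HBr/AcOH (cat. H2SO4, reflux) converts into 28-bromooctacosanoic acid F6. Slow addition of this acid to Cs2CO3 in DMF at 80 °C under high dilution (intramolecular carboxylate SN2) comes back to the route at 20.

**Further compounds**

F1 | step 6 | methyl 14-oxotetradecanoate | COC(=O)CCCCCCCCCCCCC=O
F2 | step 6 | 1-tert-butyl 16-methyl 2-[13-(benzyloxy)tridecyl]-3-hydroxyhexadecanedioate (racemic, diastereomer mixture) | COC(=O)CCCCCCCCCCCCC(O)C(CCCCCCCCCCCCCOCc1ccccc1)C(=O)OC(C)(C)C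
F3 | step 8 | methyl 28-(benzyloxy)-14-hydroxyoctacosanoate (racemic) | COC(=O)CCCCCCCCCCCCC(O)CCCCCCCCCCCCCCOCc1ccccc1
F4 | step 8 | methyl 28-(benzyloxy)-14-[(phenoxycarbonothioyl)oxy]octacosanoate (racemic) | COC(=O)CCCCCCCCCCCCC(OC(=S)Oc1ccccc1)CCCCCCCCCCCCCCOCc1ccccc1
F5 | step 8 | methyl 28-(benzyloxy)octacosanoate | COC(=O)CCCCCCCCCCCCCCCCCCCCCCCCCCCOCc1ccccc1
F6 | step 10 | 28-bromooctacosanoic acid | OC(=O)CCCCCCCCCCCCCCCCCCCCCCCCCCCBr
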